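**The ratio.** The rate constants are unknown to me, but a ratio of them can be read from the runs.

| setting | teal | grey | amber | ochre | dawn | winter | summer | autumn | noon |
|---|---|---|---|---|---|---|---|---|---|
| substrate | 0.050 M | 0.050 M | 0.050 M | 0.050 M | 0.050 M (in portions, 5, over 10 h) | 0.050 M | 0.050 M | 0.050 M | 0.050 M (fed, over 10 h) |
| partner | 0.125 M | 0.084 M | 0.19 M | 0.125 M | 0.125 M | 0.125 M | 0.125 M (fed, over 10 h) | 0.125 M (fed, over 1.0 h) | 0.125 M |
| second reagent | 0.065 M | 0.065 M | 0.065 M | 0.098 M | 0.0650 M | 0.0650 M | 0.0650 M | 0.0650 M | 0.0650 M |
| third reagent | 0.20 M | 0.20 M | 0.20 M | 0.20 M | 0.200 M | 0.200 M | 0.200 M | 0.200 M | 0.200 M |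
| remark | run made earlier | run made earlier | run made earlier | run made earlier | first portion at the start, last at 10 h | everything together at the start | all else is in the flask from the start; the feed brings no volume worth counting | all else is in the flask from the start; the feed brings no volume worth counting | all else is in the flask from the start; the feed brings no volume worth counting |
| time |  |  |  |  | 15 h | 15 h | 15 h | 15 h | 15 h |

| run | time / h | target / % | side product / % |
|---|---|---|---|
| teal | 1.33 | 4.4 | 0 |
| teal | 2.00 | 9.8 | 0.7 |
| teal | 3.00 | 17.9 | 1.6 |
| teal | 5.00 | 34.1 | 3.6 |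
| teal | 10.0 | 61.4 | 5.3 |
| teal | 15.0 | 76.3 | 6.9 |
| grey | 3.00 | 16.6 | 3.4 |
| grey | 6.00 | 34.9 | 9.9 |
| grey | 10.0 | 53.8 | 16.5 |
| grey | 12.0 | 60.5 | 17.5 |
| grey | 15.0 | 66.7 | 18.6 |
| grey | 20.0 | 74.0 | 19.2 |
| amber | 1.33 | 5.0 | 0.3 |
| amber | 4.00 | 28.5 | 0.9 |
| amber | 6.00 | 43.8 | 1.3 |
| amber | 10.0 | 65.2 | 2.1 |
| amber | 15.0 | 79.5 | 2.9 |
| amber | 20.0 | 87.5 | 1.8 |
| ochre | 4.00 | 33.1 | 3.8 |
| ochre | 8.00 | 62.3 | 5.2 |
| ochre | 10.0 | 71.8 | 6.6 |
| ochre | 15.0 | 84.7 | 8.2 |
| ochre | 20.0 | 88.9 | 6.4 |

(scatter of a reading: 0.5 percentage points)

- the flask with the highest share of target in target plus side product ("all alike" if they lie within 1.5 percentage points) (dawn / winter / summer / autumn / noon / all alike)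
- share of target in target plus side product at the end, dawn
- share of target in target plus side product at the end, winter
- share of target in target plus side product at the end, summer
- share of target in target plus side product at the end, autumn
- share of target in target plus side product at the end, noon

- in percentages every species weighs as the substrate in it: one side product counts as two

**Steep partner.** Side product over target at 15.0 h is 0.279 in grey and 0.0365 in amber, a steep fall with c_partner. I therefore suppose that partner also reacts with itself, second order. Partner's rate with substrate over its rate with itself is then S·c_substrate/c_partner, and time drops out.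

**Reading S.** Grey's side product has flattened by 20.0 h, so I treat grey as finished. I read each side product as holding one substrate that took no partner, so 9.60% of the substrate charged took none. Grey's substrate therefore used 0.0452 M of the 0.084 M of partner, and I book the rest to partner meeting itself. Dividing the two uses and scaling by the charges gives 1.96. This is S, the split constant, a selectivity factor for partner, and it is a rough value taken from charges.

**My reckoning.** Dawn's first portion gives a split of 0.157. Substrate then takes 0.0169 M of partner, which serves 33.8% of the substrate charged. I reckon the partner lost to itself at 0.0540 M counted as pairs. Noon starts with no substrate at all, so I expect dawn and noon to collapse into side product. My reckoning does not separate winter, summer and autumn, so my pick of autumn, with winter next, is a guess.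

**The forecast.** The forecast chooses noon, with 93.8% for noon, 93.3% for dawn, 91.7% for winter, 91% for autumn and 55% for summer. Its words are: “Noon is smoothest, so it is best, though only slightly.” On dawn and noon my reckoning parts from it.

**The flasks.** The highest share is in autumn, at 97.7%. Winter gives 92.6%, summer 85.7%, dawn 8.12% and noon 5.71%.

    substrate + partner → intermediate A (k = 0.0200 L mol⁻¹ s⁻¹)
    second reagent + intermediate A → intermediate B (k = 0.00190 L mol⁻¹ s⁻¹)
    third reagent + intermediate B → target (k = 3.60 × 10⁻⁴ L mol⁻¹ s⁻¹)
    2 partner → self-condensation product (k = 0.00660 L mol⁻¹ s⁻¹)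
    substrate + target → side product (k = 0.00390 L mol⁻¹ s⁻¹)
    partner + target → over-reaction product (k = 3.40 × 10⁻⁴ L mol⁻¹ s⁻¹)

**Partner lost.** Noon ends with partner, the limiting reagent, at 0% and substrate at 60.4%. Self-condensation is the largest single effect on the gap between autumn and noon: without that step the gap shrinks from 92 percentage points to 5.2 points. Dawn holds 0.0547 M of self-condensation product against my 0.0540 M. The same S gives 0.0351 M for winter, which holds 0.0376 M.

The earlier runs and the new flask were computed for substances that don't exist; the scatter is artificial.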